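The amounts in the earlier closed flasks stop moving. The late product readings of the winter and spring flasks stay close to those of the midnight flask, although the winter flask holds half the catalyst of the midnight flask and at 1.33 h reads 19.0% against 25.5%.

| flask | substrate | partner | catalyst | remark | time |
|---|---|---|---|---|---|
| midnight | 1.5 M | 1.65 M | 150 mM | run made earlier |  |
| winter | 1.5 M | 1.65 M | 75 mM | run made earlier |  |
| spring | 1.5 M | 1.65 M | 110 mM | run made earlier |  |
| larch | 1.5 M (fed, over 8.00 h) | 1.65 M | 150 mM | a stirred flask in which substrate is dosed at a steady rate over 8.00 h without added volume, worked up at 10 h | 10 h |
| oak | 1.5 M | 1.65 M | 150 mM | one stirred flow tank at steady state, fed with the mixture as stated, mean residence time 10 h |  |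
| maple | 1.5 M | 1.65 M | 150 mM | everything together in a closed stirred flask, run for 10 h | 10 h |
| alder | 1.5 M | 1.65 M (fed, over 8.00 h) | 150 mM | all but partner at the start; partner goes in evenly over 8.00 h, the run ends at 10 h | 10 h |

- midnight (time / h: product / %, substrate / %): 1.33: 25.5, 75.9; 4.00: 26.4, 73.8; 6.00: 25.9, 71.8; 10.0: 27.2, 73.6
- winter (time / h: product / %, substrate / %): 0.667: 14.2, 85.5; 1.33: 19.0, 79.3; 3.00: 24.7, 72.5; 8.00: 27.2, 72.9
- spring (time / h: product / %, substrate / %): 2.00: 24.7, 74.4; 4.00: 24.8, 72.6; 6.00: 26.5, 72.2; 8.00: 25.9, 73.4

(readings scatter by 1 percentage point)

- the stated concentrations are those of everything mixed, before any reaction; amounts are the same in each set-up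
- the numbers in the tables scatter with a standard deviation of 1 percentage point
- the feed brings no volume worth counting
- the earlier runs were made in a closed, stirred flask

- the set-up with the highest amount of product at the outlet or at the end, in percent of the substrate put in ("none" if the first two lie within 2 percentage points) (larch / oak / maple / alder / none)
- amount of product at the outlet or at the end, in percent of the substrate put in, larch
- amount of product at the outlet or at the end, in percent of the substrate put in, oak
- amount of product at the outlet or at the end, in percent of the substrate put in, maple
- amount of product at the outlet or at the end, in percent of the substrate put in, alder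

A plateau that ignores the catalyst suggests thermodynamic control, where the stopping point is an equilibrium. The number to carry is then the balance quotient, the equilibrium constant: product concentration divided by free substrate times free partner.

It can be reached in two ways. The midnight product readings from 4.00 h onward average 26.5%, which gives 0.288 M⁻¹. The spring substrate readings average 73.2%, so the missing part is counted as product, and that gives 0.294 M⁻¹. These are different flasks, catalyst loadings and species, and the two implied product shares differ by 0.35 percentage points against a scatter of 1 point per reading. The two ways therefore agree within the scatter, and their mean is the reading carried forward as the balance quotient 0.291 M⁻¹.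

Whether the maple flask reaches that balance is a question of time. The winter flask stands at 24.7% after 3.00 h, and the maple flask has twice that catalyst and 10 h, longer than those hours.

In this reckoning, the product concentration x solves quotient × (substrate − x) × (partner − x) = x, and the smaller root gives 26.7% of the substrate charged for maple. Larch and alder have their full charges 2.00 h before the end, so they aim at the same value. For the oak tank, which keeps taking in fresh mixture, the quotient is a ceiling rather than a value.

The forecast gives 26.4% for larch, 25.2% for oak, 26.5% for maple and 26.4% for alder, with best none, noting that “Both fed flasks hold the same totals”. Its maple value is lower than this reckoning's.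

The simulation gives 26.8% for larch, 25.5% for oak, 26.8% for maple and 26.8% for alder, so best is none.

    substrate + partner + catalyst ⇌ catalyst + product (K = 0.293 M⁻¹, k = 2.32 M⁻² h⁻¹)

The maple flask stops where it does because of the return of product to substrate and partner: with that return it ends at 26.8%, and without it at 88.3%. The balance quotient 0.291 M⁻¹ had given 26.7% for this flask. A neighbour of maple charged with 0.41 M of partner reckons by the same quotient to 7.84%, and that neighbour flask holds 7.88%.

The runs were computed with constants of no real substance; noise was put on by code.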